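(Readings and results stem from a simulated flask for substances that don't exist; noise was put on by code.)

The readings are slow to show an endpoint: Wednesday's run is still creeping from 69% to 75% of target over its last interval, so for the long limit I ask the charges, not the clock.

the same everywhere: starting material 0.26 M; free catalyst 0.36 mM; impurity 0.17 mM; added ligand 1.5 mM
- Wednesday's: coupling partner 0.33 M (in portions, 4); second substrate 0.052 M; run made earlier; portions every 8.0 s
- Sunday's: coupling partner 0.51 M (in portions, 4); second substrate 0.052 M; run made earlier; portions every 8.0 s
- Thursday's: coupling partner 0.234 M (in portions, 4); second substrate 0.026 M; run made earlier; portions every 8.0 s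
- flask: coupling partner 0.234 M (in portions, 4); second substrate 0.0520 M; the portions of coupling partner follow each other after 8.0 s, the first at the start; time 3.0 min

| run | time / min | starting material / % | target / % |
|---|---|---|---|
| Wednesday's | 0.667 | 74 | 27 |
| Wednesday's | 1.33 | 45 | 55 |
| Wednesday's | 2.00 | 31 | 69 |
| Wednesday's | 2.50 | 24 | 75 |
| Sunday's | 0.333 | 86 | 14 |
| Sunday's | 0.833 | 44 | 56 |
| Sunday's | 1.50 | 19 | 82 |
| Sunday's | 2.50 | 4 | 95 |
| Thursday's | 0.667 | 76 | 24 |
| Thursday's | 1.33 | 54 | 47 |
| Thursday's | 2.00 | 43 | 59 |
| Thursday's | 2.50 | 37 | 63 |

(standard deviation of a reading: 1.5 percentage points)

- how much of the starting material has reacted by 3.0 min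
- how much target there is at 3.0 min, in percent of the starting material charged
- amount of target if the flask were left three thousand times as long, in percent of the starting material charged

In Wednesday's run, starting material and target add up to 99.0% at the last reading, with a scatter of 1.5 percentage points on each, so I count reacted starting material as target. In this flask the coupling partner charged is less than the two substrates together, 0.234 M against 0.312 M, which makes it the limiting reagent. My first way is a plain count: I pay the whole charge of second substrate out of the coupling partner and express the remainder as a fraction of the starting material charged, and I call this the partner margin.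

f = (0.234 M − 0.0520 M) / 0.26 M = 70.0%

The forecast gives 60% reacted (56% to 64%), 60% of target (56% to 64%), and 72% in the long limit (69% to 76%), and its ground for the last is this: “Selectivity therefore sets the endpoint.”

The second way divides the loss rate of second substrate by that of starting material, so that coupling partner, catalyst and time cancel. With a and s the fractions left of each charge, and S the selectivity factor:

s = a^S

The forecast's 72% means a = 28.0%, and the partner balance then leaves:

s = 10.0%, S = ln s / ln a = 1.81

The two ways part by 2 points, and that gap is the unspent second substrate, worth 2.00% of the starting material charged. The count cheats if s stays above zero, the ratio if its S, read through the scatter, is too low. That gap is s times the charge ratio of 0.200, so it is small only if s is small, and my S of 1.81 is the forecast's 72% read back, not a second finding. With S = 1 the same balance gives 75.0% of target, so I commit to between 70.0% and 75.0% in the long limit, the upper end resting on S being no lower than 1, as the forecast's reading of about 1.8 has it.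

The flask gives 58.2% reacted and 58.2% of target at 3.0 min, and 70.0% of target in the long limit, each inside the forecast's range.

    second substrate + coupling partner + free catalyst → free catalyst + second product (k = 5400 M⁻² s⁻¹)
    second substrate + free catalyst ⇌ idle complex A, settled at all times (K = 71.0 M⁻¹)
    free catalyst + impurity → spent catalyst (k = 5800 M⁻¹ s⁻¹)
    starting material + coupling partner + free catalyst → free catalyst + target (k = 570 M⁻² s⁻¹)
    free catalyst + added ligand ⇌ idle complex B, settled at all times (K = 270 M⁻¹)

At 3.00 min this flask keeps 0.027% of its second substrate against 42% of its starting material. Its target plus the 13% of coupling partner left, counted on the starting material charged, comes to 69.9%, against a margin of 70.0%. The neighbouring flask with 0.021 M of second substrate has a margin of 81.9%, and at 3.00 min it holds 66.9% of target and 17% of its coupling partner, which together make 82.2%.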